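**Retrosynthetic overview**
1. Both benzene rings are bought intact: ring B as 3,5-dibromosalicylaldehyde 1 and ring A as 5-bromo-2-methoxyphenol 2. No ring is formed, and all three bromines and the OMe group are in place from the start.
2. Key disconnection: the diaryl ether C–O bond. It is made first, by dehydrative cross-coupling of the two phenols with chloroimidazolinium salt 3. Phenol 1 becomes the electrophile through uronium salt 4 and orthoamide 5, giving aldehyde 6.
3. Second disconnection: the ring B C–OH bond. It traces back to the formyl group that activated the coupling (Baeyer–Villiger via formate 7, then methanolysis) and gives target 8.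
4. Logic: the ring B bromines sit meta to OH and ortho/para to the ether oxygen. Late bromination cannot deliver this pattern, but 1 already carries it.

Assumption: the SMILES has no stereodescriptor, and the molecule has no stereocentre and no hindered axis (the diaryl ether rotates freely). It is therefore achiral and no enantiomer has to be selected.

**Route**

Step 1
Reactants: 1 3,5-dibromosalicylaldehyde; 2 5-bromo-2-methoxyphenol; 3 2-chloro-1,3-dimethylimidazolinium chloride
Product: 6 3,5-dibromo-2-(5-bromo-2-methoxyphenoxy)benzaldehyde, via aryloxyimidazolinium chloride 4 (not isolated), via bis(aryloxy)imidazolidine 5 (not isolated)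
Conditions: 1, K3PO4 (anhydrous, milled, 2.5 equiv), 4 Å MS, MeCN, rt; 3 (1.05 equiv), 0 °C to rt, 1 h; then 2 (1.05 equiv), 80 °C, 16 h
Reagents that add atoms: none
Why: Proposed new method: dehydrative cross-etherification of two phenols, in which 3 turns the more acidic phenol 1 into the cationic O-aryl isouronium salt 4, whose ipso carbon is activated by the ortho formyl group, the two bromines and a neutral urea leaving group; deprotonated 2 adds to the amidinium carbon to give orthoamide 5, which collapses by a four-centre concerted nucleophilic aromatic substitution (ring A oxygen onto the ring B ipso carbon, or the equivalent ion-pair addition–elimination) driven by formation of the urea C=O; aryloxide exchange at the amidinium carbon is harmless because either oxygen gives the same ether 6, homo-coupling is disfavoured because only ring B is electrophilic and only 2 is a good nucleophile, and the fully N-alkylated reagent blocks any O-to-N aryl shift; the closest known reaction types are deoxyfluorination of phenols through 2-aryloxyimidazolium salts, the Newman–Kwart and Chapman 1,3-aryl shifts, and phosphonium-mediated SNAr etherification of tautomerisable heteroaryl-ols, none of which has been shown to join two carbocyclic phenols.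

Step 2
Reactants: 6 3,5-dibromo-2-(5-bromo-2-methoxyphenoxy)benzaldehyde
Product: 8 3,5-dibromo-2-(5-bromo-2-methoxyphenoxy)phenol, via aryl formate 7 (not isolated)
Conditions: mCPBA (2 equiv), CH2Cl2, 40 °C, 16 h; aqueous Na2S2O3/NaHCO3 wash of the crude; then MeOH, cat. HCl, rt, 2 h
Reagents that add atoms: mCPBA (3-chloroperoxybenzoic acid), O=C(OO)c1cccc(Cl)c1
Why: Baeyer–Villiger (Dakin-type) oxidation, in which the Criegee adduct of the aldehyde expels 3-chlorobenzoate with migration of the aryl group (favoured over hydride shift by the ortho aryloxy lone pair), and acid-catalysed methanolysis of formate 7 after the peracid has been destroyed frees the phenol without touching the aryl bromides, the methyl ether or the diaryl ether; no stereocentre is formed.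

**Compound list**
1 | 3,5-dibromo-2-hydroxybenzaldehyde (3,5-dibromosalicylaldehyde) | O=Cc1cc(Br)cc(Br)c1O | starting material
2 | 5-bromo-2-methoxyphenol | COc1ccc(Br)cc1O | starting material
3 | 2-chloro-1,3-dimethylimidazolinium chloride | CN1CC[N+](C)=C1Cl.[Cl-] | starting material
4 | 2-(2,4-dibromo-6-formylphenoxy)-1,3-dimethyl-4,5-dihydro-1H-imidazol-3-ium chloride | CN1CC[N+](C)=C1Oc1c(C=O)cc(Br)cc1Br.[Cl-] | intermediate
5 | 3,5-dibromo-2-{[2-(5-bromo-2-methoxyphenoxy)-1,3-dimethylimidazolidin-2-yl]oxy}benzaldehyde | CN1CCN(C)C1(Oc1cc(Br)ccc1OC)Oc1c(C=O)cc(Br)cc1Br | intermediate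
6 | 3,5-dibromo-2-(5-bromo-2-methoxyphenoxy)benzaldehyde | COc1ccc(Br)cc1Oc1c(C=O)cc(Br)cc1Br | intermediate
7 | 3,5-dibromo-2-(5-bromo-2-methoxyphenoxy)phenyl formate | COc1ccc(Br)cc1Oc1c(OC=O)cc(Br)cc1Br | intermediate
8 | 3,5-dibromo-2-(5-bromo-2-methoxyphenoxy)phenol | COc1ccc(Br)cc1Oc1c(O)cc(Br)cc1Br | target

**Totals**
Total step count: 2. Longest linear sequence: 2.

**Steps most likely to fail**
The route has only two steps, so both are ranked and there is no third to rank.

1. Step 1 (the proposed new step).
   - Risks: aryloxide exchange may park the material as the unreactive ring A uronium / ring B phenoxide pair. The ipso carbon is crowded by Br and CHO. Traces of water hydrolyse 4 back to 1.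
   - One leak is convergent: if chloride captures 4 at the ipso carbon, the resulting ortho-formyl aryl chloride is still an SNAr partner for 2.
   - Fallback (known chemistry): it sets out from 2 and comes back at 6. Compound 2 is heated with bought 3,5-dibromo-2-fluorobenzaldehyde F1 and K2CO3 in N,N-dimethylacetamide at 100 °C. Classical addition–elimination SNAr at the C–F carbon ortho to the formyl group gives 6 directly, and step 2 follows unchanged.

2. Step 2.
   - Risks: the aldehyde is hindered and its ring is electron-poor. The Criegee adduct may therefore form slowly, or hydride may migrate in place of aryl to give the carboxylic acid.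
   - Fallback: it sets out from 6 and comes back at 8, and it makes use of that very acid. Compound 6 is oxidised on purpose (NaClO2, NaH2PO4, 2-methyl-2-butene, tBuOH/H2O, Pinnick oxidation) to 3,5-dibromo-2-(5-bromo-2-methoxyphenoxy)benzoic acid F2.
   - F2 is then irradiated (about 400 nm LED, 35 °C, MeCN) with LiOH, Cu(OTf)2 and Cu(O2CC4H3S), the thiophene-2-carboxylate of monovalent copper. Ligand-to-metal charge transfer in the divalent copper carboxylate triggers decarboxylation. The aryl radical is captured at copper and coupled to give 3,5-dibromo-2-(5-bromo-2-methoxyphenoxy)phenyl thiophene-2-carboxylate F3, which LiOH in THF/H2O cleaves to 8.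

**Further compounds**
F1 | step 1 | 3,5-dibromo-2-fluorobenzaldehyde | O=Cc1cc(Br)cc(Br)c1F
F2 | step 2 | 3,5-dibromo-2-(5-bromo-2-methoxyphenoxy)benzoic acid | COc1ccc(Br)cc1Oc1c(C(=O)O)cc(Br)cc1Br
F3 | step 2 | 3,5-dibromo-2-(5-bromo-2-methoxyphenoxy)phenyl thiophene-2-carboxylate | COc1ccc(Br)cc1Oc1c(OC(=O)c2cccs2)cc(Br)cc1Br
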